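Its constants stand for no real mixture; the rest is arithmetic.

J2 grows from free J, squared, so in these flasks I wanted to know how much of the released J stood free, and for how long.

    E → X (k1 = 1.1 /s)
    E ⇌ G (K2 = 2.7, k2 = 0.12 /s)
    L → J (k3 = 0.14 /s)
    J + X ⇌ J.X (K4 = 340 /M, k4 = 250 /M/s)
    2 J → J2 (k5 = 29 /M/s)

all flasks: time 15 s
- Tuesday's: L 5.0 mM (fed, over 6.0 s); E 1.50 equiv; all else is in the flask from the start; the feed brings no volume worth counting
- Friday's: L 5.0 mM; E 1.50 equiv; everything together at the start
- Wednesday's: L 5.0 mM; E 1.50 equiv (fed, over 6.0 s); all else is in the flask from the start; the feed brings no volume worth counting
- Saturday's: L 5.0 mM (in portions, 2, over 6.0 s); E 1.50 equiv; first portion at the start, last at 6.0 s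

- percentages count the L that a species holds: one J2 counts as two
- a doubled species enters its step squared and goes two at a time
- run time (Tuesday's): 15 s

- the flask that comes out highest in amount of J2, in percent of the L charged; "all alike" if 1.5 percentage points covers them all (Tuesday's / Friday's / Wednesday's / Saturday's / all alike)
- amount of J2 at the end, in percent of the L charged, Tuesday's
- amount of J2 at the end, in percent of the L charged, Friday's
- amount of J2 at the end, in percent of the L charged, Wednesday's
- amount of J2 at the end, in percent of the L charged, Saturday's

I began with Friday's and the bare road, L releasing J and J pairing. The square of the released fraction, integrated in closed form over 15 s, came to 5.98 s, and twice the pairing constant times 5.0 mM times that gave 173% of the L charged, more than the charge, so that figure, in which the pairing uses up no J, could not stand. Then I added X. E goes to X at 1.1 /s, faster than by the forward step to G at 0.12 /s, and from these two constants I reckoned 6.76 mM of X, free and bound together. Against a released pool of 4.39 mM at the end, the binding balance with 340 /M put 2.58 mM into J.X and left 0.413 free. This free share, [J] over [J] + [J.X], enters squared and brought the number down to 29.5%. Last I let J2 draw on its own pool, taking the late pool short by half the J2 made, and that gave 20.4% for Friday's.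

For Tuesday's, the feed of 6.0 s left 67.7% of the L unreleased at its end. I left out the seconds of the feed itself, and the integral from there came to 3.58 s, less than Friday's. With the same free share and correction, Tuesday's came to 14.0%, and I set Saturday's beside it. On Wednesday's the feed of 6.0 s is longer than the 0.630 s half-life of E by its step to X alone, so X arrives with the feed, and I took the free share to stand higher early; I put that flask above Friday's without a number.

The forecast named Wednesday's, with 13% for Tuesday's, 19% for Friday's, 22% for Wednesday's and 13% for Saturday's, on the ground that “Feeding E late leaves J poorly captured early and gives the most J2”; its Friday's and Tuesday's stand below my 20.4% and 14.0%.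

The flasks gave 13.0% on Tuesday's, 19.4% on Friday's, 21.9% on Wednesday's and 12.4% on Saturday's, with Wednesday's highest. On Saturday's the binding of J to X relaxed with a half-life of 0.302 s at 15.0 s, far shorter than the 5.0 s of L releasing J. That is a pre-equilibrium on Saturday's, and on Friday's the table gave a free share of 0.374 at 15.0 s against my 0.413. The neighbour of Saturday's with 3.80 equiv of E held 14.7 mM of free X at 15.0 s, for which the binding constant gives a free share of 0.167, and it stood at 3.15% J2 with a free share in the table of 0.172.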